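The route rests on cutting the bond between the guaiacyl ring and C7, the acetal-level benzylic carbon of tetrahydrofuran ring B (O, C7, C8, C8', C9'), next to the hydroxylated ring-fusion carbon C8. In the key step an arylzinc reagent from silyl-protected 4-bromoguaiacol is joined to the C7 oxocarbenium ion released from an anomeric phenyl sulfone of the finished cis-fused 3,7-dioxabicyclo[3.3.0]octane core, which already carries the other aryl group on ring A. Ring A shields the concave face and the C8 zinc alkoxide sits on the convex face, so the aryl–C7 bond and the C7 stereocentre should form together. A catalytic asymmetric allylation sets C7' and C8', which relay C8 and C7.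

Key step: step 7

Remark: lignan numbering is used (C7/C7' benzylic, C8/C8' ring fusion, C9/C9' OCH2; C8 bears the hydroxyl); ring A = O, C7', C8', C8, C9. The silyl ethers 3 and 10 are taken as catalogue compounds; otherwise each is one silylation (TBSCl, imidazole, DMF) of vanillin or 4-bromo-2-methoxyphenol.

Step 1
Reactants: 1 3-methylidenedihydrofuran-2(3H)-one (α-methylene-γ-butyrolactone)
Product: 2 3-(bromomethyl)furan-2(5H)-one
Conditions: NBS, AIBN (cat.), PhCF3, 85 °C
Reagents that add atoms: N-bromosuccinimide, O=C1CCC(=O)N1Br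
Why: Wohl–Ziegler allylic bromination, in which hydrogen abstraction at the ring CH2 next to the exocyclic alkene gives an allyl radical that takes bromine at its primary terminus to give the conjugated butenolide; any allylic regioisomer would lead to the same allylchromium reagent in step 2.

Step 2
Reactants: 2 3-(bromomethyl)furan-2(5H)-one; 3 4-(tert-butyldimethylsilyloxy)-3-methoxybenzaldehyde
Product: 5 (4R)-4-[(S)-[4-(tert-butyldimethylsilyloxy)-3-methoxyphenyl](hydroxy)methyl]-3-methylidenedihydrofuran-2(3H)-one, via TMS ether 4 (not isolated)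
Conditions: CrCl2 (10 mol%), chiral 1,8-bis(4-isopropyl-4,5-dihydrooxazol-2-yl)-3,6-diphenyl-9H-carbazole ligand (12 mol%, antipode chosen for Si-face attack), iPr2NEt (30 mol%), Mn powder, TMSCl, THF, 0 → 23 °C; then 1 M HCl, THF, 0 °C
Reagents that add atoms: none
Why: Catalytic enantioselective Nozaki–Hiyama–Kishi-type 2-(alkoxycarbonyl)allylation, in which the allylchromium reagent (trivalent chromium) adds through its ring carbon in a closed chair transition state, the ligand selecting the Si face of the aldehyde (C7', S) and the ring-locked E-type allyl geometry giving the anti adduct that fixes C8' (R); TMSCl frees chromium for turnover and the TMS ether is cleaved on work-up.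

Step 3
Reactants: 5 (4R)-4-[(S)-[4-(tert-butyldimethylsilyloxy)-3-methoxyphenyl](hydroxy)methyl]-3-methylidenedihydrofuran-2(3H)-one
Product: 6 (3S,4R)-4-[(S)-[4-(tert-butyldimethylsilyloxy)-3-methoxyphenyl](hydroxy)methyl]-3-hydroxy-3-(hydroxymethyl)dihydrofuran-2(3H)-one
Conditions: OsO4 (2 mol%), NMO, acetone/H2O, 23 °C
Reagents that add atoms: N-methylmorpholine N-oxide, C[N+]1([O-])CCOCC1 (oxygen passed on through OsO4, O=[Os](=O)(=O)=O); water, O
Why: Upjohn dihydroxylation, in which OsO4 should add to the exocyclic alkene on the lactone face opposite the bulky C8' substituent, setting C8 with the tertiary hydroxyl cis to H-8' and the new CH2OH cis to the benzylic arm.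

Step 4
Reactants: 6 (3S,4R)-4-[(S)-[4-(tert-butyldimethylsilyloxy)-3-methoxyphenyl](hydroxy)methyl]-3-hydroxy-3-(hydroxymethyl)dihydrofuran-2(3H)-one
Product: 7 (3aR,4S,6aS)-4-[4-(tert-butyldimethylsilyloxy)-3-methoxyphenyl]-6a-hydroxytetrahydro-1H,3H-furo[3,4-c]furan-1-one
Conditions: CSA (10 mol%), 4 Å molecular sieves, CH2Cl2, 23 °C
Reagents that add atoms: none
Why: Acid-catalysed benzylic cyclodehydration (SN1), in which the electron-rich C7' cation is captured by the C9 hydroxyl to close ring A cis-fused to the lactone, with allylic strain (H-8' in the plane of the cation) placing the aryl group on the convex face, the same C7' configuration (S) as set in step 2.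

Step 5
Reactants: 7 (3aR,4S,6aS)-4-[4-(tert-butyldimethylsilyloxy)-3-methoxyphenyl]-6a-hydroxytetrahydro-1H,3H-furo[3,4-c]furan-1-one
Product: 8 (3aR,4S,6aS)-4-[4-(tert-butyldimethylsilyloxy)-3-methoxyphenyl]tetrahydro-1H,3H-furo[3,4-c]furan-1,6a-diol (C7 anomers)
Conditions: iBu2AlH (3 equiv), CH2Cl2, −78 °C; aq. potassium sodium tartrate
Reagents that add atoms: none
Why: Partial reduction of a γ-lactone, which should stop at the aluminium hemiacetal at low temperature and give the lactol on work-up; the anomeric centre is erased in step 7.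

Step 6
Reactants: 8 (3aR,4S,6aS)-4-[4-(tert-butyldimethylsilyloxy)-3-methoxyphenyl]tetrahydro-1H,3H-furo[3,4-c]furan-1,6a-diol
Product: 9 (3aR,4S,6aS)-4-[4-(tert-butyldimethylsilyloxy)-3-methoxyphenyl]-1-(phenylsulfonyl)tetrahydro-1H,3H-furo[3,4-c]furan-6a-ol (C7 anomers)
Conditions: PhSO2H, CaCl2, CH2Cl2, 23 °C
Reagents that add atoms: benzenesulfinic acid, O=S(O)c1ccccc1
Why: Known preparation of 2-benzenesulfonyl cyclic ethers from lactols, by exchange of the lactol hydroxyl for sulfinate through the C7 oxocarbenium ion; the tertiary C8 alcohol cannot ionise and C8 has no hydrogen to eliminate.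

Step 7
Reactants: 9 (3aR,4S,6aS)-4-[4-(tert-butyldimethylsilyloxy)-3-methoxyphenyl]-1-(phenylsulfonyl)tetrahydro-1H,3H-furo[3,4-c]furan-6a-ol; 10 (4-bromo-2-methoxyphenoxy)(tert-butyl)dimethylsilane
Product: 13 (1S,3aS,4R,6aR)-1,4-bis[4-(tert-butyldimethylsilyloxy)-3-methoxyphenyl]tetrahydro-1H,3H-furo[3,4-c]furan-3a-ol (bis-TBS ether of the target), via aryl Grignard reagent 11 (not isolated), via diarylzinc 12 (not isolated)
Conditions: 10 (3.3 equiv), Mg, THF, 40 °C; ZnBr2 (1.65 equiv), THF, 23 °C; then 9, THF, 23 °C; aqueous work-up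
Reagents that add atoms: none
Why: The first aryl–zinc bond is spent on the C8 hydroxyl, and the Lewis-acidic ZnBr2/MgBr2 medium then ionises the anomeric sulfone to the C7 oxocarbenium ion of ring B (directly or through the C7–C8 epoxide), which takes an aryl group from zinc with loss of zinc sulfinate. The closest known reaction type is the substitution of 2-benzenesulfonyl cyclic ethers by organozinc reagents made from Grignard reagents and ZnBr2, a C-glycosylation of the oxocarbenium type. No ring is closed; the step only joins the two fragments. The new C7 stereocentre is controlled by the substrate: ring A is folded under the concave face of the cis-fused bicycle and the C8 zinc alkoxide, which carries the aryl group to be transferred, lies on the convex face, so the aryl group should enter cis to the C8 oxygen and exo (7R). The selectivity needed is convex-face over concave-face attack, secured by the bicyclic shape and the alkoxide, together with the regiochemistry on the arene, fixed by the position of bromine in 10. Elimination to an enol ether cannot compete because C8 is quaternary.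

Step 8
Reactants: 13 (1S,3aS,4R,6aR)-1,4-bis[4-(tert-butyldimethylsilyloxy)-3-methoxyphenyl]tetrahydro-1H,3H-furo[3,4-c]furan-3a-ol
Product: 14 8-hydroxypinoresinol
Conditions: Bu4NF, AcOH, THF, 0 °C
Reagents that add atoms: none
Why: Fluoride cleavage of both aryl silyl ethers (desilylation), buffered with AcOH so that free phenoxides cannot open the benzylic ethers through quinone methides; no stereocentre is touched.

Compound list
1 | 3-methylidenedihydrofuran-2(3H)-one (α-methylene-γ-butyrolactone) | C=C1CCOC1=O | starting material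
2 | 3-(bromomethyl)furan-2(5H)-one | BrCC1=CCOC1=O | intermediate
3 | 4-(tert-butyldimethylsilyloxy)-3-methoxybenzaldehyde | COc1cc(C=O)ccc1O[Si](C)(C)C(C)(C)C | starting material
4 | (4R)-4-[(S)-[4-(tert-butyldimethylsilyloxy)-3-methoxyphenyl](trimethylsilyloxy)methyl]-3-methylidenedihydrofuran-2(3H)-one | C=C1C(=O)OC[C@@H]1[C@H](O[Si](C)(C)C)c1ccc(O[Si](C)(C)C(C)(C)C)c(OC)c1 | intermediate (not isolated)
5 | (4R)-4-[(S)-[4-(tert-butyldimethylsilyloxy)-3-methoxyphenyl](hydroxy)methyl]-3-methylidenedihydrofuran-2(3H)-one | C=C1C(=O)OC[C@@H]1[C@H](O)c1ccc(O[Si](C)(C)C(C)(C)C)c(OC)c1 | intermediate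
6 | (3S,4R)-4-[(S)-[4-(tert-butyldimethylsilyloxy)-3-methoxyphenyl](hydroxy)methyl]-3-hydroxy-3-(hydroxymethyl)dihydrofuran-2(3H)-one | OC[C@]1(O)C(=O)OC[C@@H]1[C@H](O)c1ccc(O[Si](C)(C)C(C)(C)C)c(OC)c1 | intermediate
7 | (3aR,4S,6aS)-4-[4-(tert-butyldimethylsilyloxy)-3-methoxyphenyl]-6a-hydroxytetrahydro-1H,3H-furo[3,4-c]furan-1-one | COc1cc([C@H]2OC[C@]3(O)C(=O)OC[C@H]23)ccc1O[Si](C)(C)C(C)(C)C | intermediate
8 | (3aR,4S,6aS)-4-[4-(tert-butyldimethylsilyloxy)-3-methoxyphenyl]tetrahydro-1H,3H-furo[3,4-c]furan-1,6a-diol (C7 anomers) | COc1cc([C@H]2OC[C@]3(O)C(O)OC[C@H]23)ccc1O[Si](C)(C)C(C)(C)C | intermediate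
9 | (3aR,4S,6aS)-4-[4-(tert-butyldimethylsilyloxy)-3-methoxyphenyl]-1-(phenylsulfonyl)tetrahydro-1H,3H-furo[3,4-c]furan-6a-ol (C7 anomers) | COc1cc([C@H]2OC[C@]3(O)C(S(=O)(=O)c4ccccc4)OC[C@H]23)ccc1O[Si](C)(C)C(C)(C)C | intermediate
10 | (4-bromo-2-methoxyphenoxy)(tert-butyl)dimethylsilane | COc1cc(Br)ccc1O[Si](C)(C)C(C)(C)C | starting material
11 | [4-(tert-butyldimethylsilyloxy)-3-methoxyphenyl]magnesium bromide | COc1cc([Mg]Br)ccc1O[Si](C)(C)C(C)(C)C | intermediate (not isolated)
12 | bis[4-(tert-butyldimethylsilyloxy)-3-methoxyphenyl]zinc | COc1cc([Zn]c2ccc(O[Si](C)(C)C(C)(C)C)c(OC)c2)ccc1O[Si](C)(C)C(C)(C)C | intermediate (not isolated)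
13 | (1S,3aS,4R,6aR)-1,4-bis[4-(tert-butyldimethylsilyloxy)-3-methoxyphenyl]tetrahydro-1H,3H-furo[3,4-c]furan-3a-ol | COc1cc([C@H]2OC[C@]3(O)[C@@H](c4ccc(O[Si](C)(C)C(C)(C)C)c(OC)c4)OC[C@H]23)ccc1O[Si](C)(C)C(C)(C)C | intermediate
14 | 8-hydroxypinoresinol, (1S,3aS,4R,6aR)-1,4-bis(4-hydroxy-3-methoxyphenyl)tetrahydro-1H,3H-furo[3,4-c]furan-3a-ol (7R,8S,7'S,8'R) | COc1cc([C@H]2OC[C@]3(O)[C@@H](c4ccc(O)c(OC)c4)OC[C@H]23)ccc1O | target

Total step count: 8. Longest linear sequence: 8 steps (1 → 14); the aryl bromide 10 enters in step 7.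

Steps most likely to fail

Step 7. After ionisation the neighbouring C8 alkoxide may close onto C7 to give an epoxide that opens slowly or without facial bias, or the oxocarbenium ion may decompose before aryl transfer. The fallback sets out from lactol 8 and still forms the aryl–C7 bond. Excess aryl Grignard reagent 11 (THF, −40 → 0 °C) adds to the open hydroxy-aldehyde form of 8 to give (3S,4R,5S)-5-[4-(tert-butyldimethylsilyloxy)-3-methoxyphenyl]-3-[[4-(tert-butyldimethylsilyloxy)-3-methoxyphenyl](hydroxy)methyl]-4-(hydroxymethyl)tetrahydrofuran-3-ol F1 as a mixture of C7 epimers. Acid-catalysed cyclodehydration (CSA, CH2Cl2, 0 °C) then ionises the benzylic C7 alcohol, and the C9' hydroxyl closes ring B with the aryl group eclipsing the small C8 hydroxyl (allylic strain). This comes back to the route at 13.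

Step 2. The cyclic, ester-conjugated allylchromium reagent may add with poor facial selectivity on the aldehyde or poor anti selectivity, or the adduct may translactonise. The fallback sets out from aldehyde 3 and uses auxiliary control. Lithiated (S)-4-benzyl-2-oxazolidinone opens itaconic anhydride at its non-conjugated carbonyl to give 4-[(S)-4-benzyl-2-oxooxazolidin-3-yl]-2-methylidene-4-oxobutanoic acid F2, and MeI/K2CO3 (DMF) gives its methyl ester F3. Enolisation with Bu2BOTf/iPr2NEt and addition of 3 (syn-selective boron aldol through a chair transition state) should give the adduct methyl (3S)-3-[(S)-[4-(tert-butyldimethylsilyloxy)-3-methoxyphenyl](hydroxy)methyl]-4-[(S)-4-benzyl-2-oxooxazolidin-3-yl]-2-methylidene-4-oxobutanoate F4 with C7' (S) and C8' in place. LiBH4 (THF, H2O, 0 °C) removes the auxiliary reductively, and the freed primary C9' alkoxide lactonises onto the methyl ester. This comes back to the route at 5.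

Step 4. Acid may translactonise the hydroxy lactone, remove the aryl silyl ether, or let the C7' cation close with the aryl group on the concave face. The fallback sets out from triol 6 and avoids a cation. Selective sulfonylation of the primary C9 hydroxyl (TsCl, pyridine, 0 °C) gives [(3S,4R)-4-[(S)-[4-(tert-butyldimethylsilyloxy)-3-methoxyphenyl](hydroxy)methyl]-3-hydroxy-2-oxotetrahydrofuran-3-yl]methyl 4-methylbenzenesulfonate F5. On warming in pyridine the C7' hydroxyl displaces the tosylate (5-exo-tet SN2 at C9, retention at C7'). This comes back to the route at 7.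

Further compounds
F1 | step 7 | (3S,4R,5S)-5-[4-(tert-butyldimethylsilyloxy)-3-methoxyphenyl]-3-[[4-(tert-butyldimethylsilyloxy)-3-methoxyphenyl](hydroxy)methyl]-4-(hydroxymethyl)tetrahydrofuran-3-ol (C7 epimers) | COc1cc([C@H]2OC[C@](O)(C(O)c3ccc(O[Si](C)(C)C(C)(C)C)c(OC)c3)[C@@H]2CO)ccc1O[Si](C)(C)C(C)(C)C
F2 | step 2 | 4-[(S)-4-benzyl-2-oxooxazolidin-3-yl]-2-methylidene-4-oxobutanoic acid | C=C(CC(=O)N1[C@@H](Cc2ccccc2)COC1=O)C(=O)O
F3 | step 2 | methyl 4-[(S)-4-benzyl-2-oxooxazolidin-3-yl]-2-methylidene-4-oxobutanoate | C=C(CC(=O)N1[C@@H](Cc2ccccc2)COC1=O)C(=O)OC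
F4 | step 2 | methyl (3S)-3-[(S)-[4-(tert-butyldimethylsilyloxy)-3-methoxyphenyl](hydroxy)methyl]-4-[(S)-4-benzyl-2-oxooxazolidin-3-yl]-2-methylidene-4-oxobutanoate | COC(=O)C(=C)[C@H](C(=O)N1[C@@H](Cc2ccccc2)COC1=O)[C@H](O)c1ccc(O[Si](C)(C)C(C)(C)C)c(OC)c1
F5 | step 4 | [(3S,4R)-4-[(S)-[4-(tert-butyldimethylsilyloxy)-3-methoxyphenyl](hydroxy)methyl]-3-hydroxy-2-oxotetrahydrofuran-3-yl]methyl 4-methylbenzenesulfonate | Cc1ccc(S(=O)(=O)OC[C@]2(O)C(=O)OC[C@@H]2[C@H](O)c2ccc(O[Si](C)(C)C(C)(C)C)c(OC)c2)cc1
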